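**Retrosynthetic overview**

- The strategy rests on the 1,2-dioxolane ring (O–O, C3, C4, C5; acid-chain numbering: C1 CO2H, C2, ring C3–C4–C5, C6, C7 methine), in which C3 and C5 are a 1,3-pair of fully substituted carbinol carbons. Cutting only the O–O bond leaves a stereodefined ditertiary 1,3-diol, used as its 1,3-bis(aminooxy) derivative 31.
- The only ring is closed in step 20: 31 is oxidised to a seven-membered cyclic cis-hyponitrite, N2 is lost, and the two tertiary alkoxyl radicals recombine to dioxolane 35.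
- After ring closure, C10=C11 is made by Julia–Kocienski olefination with phenyltetrazolyl sulfone 7 (C11–C15, from cinnamyl bromide and tert-butyl acetate), and C1 is then raised to the acid.
- Before it, C7 comes from (R)-citronellal; C5 and then C3 are set by two rounds of Zr-catalysed methylalumination/formaldehyde, Sharpless epoxidation (D-(−)- then L-(+)-tartrate) and hydride opening, linked by oxidation and Ohira–Bestmann alkynylation. The citronellal alkene masks C10 until just before the key step.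

Key step: step 20

Remark: carbons are numbered along the acid chain (C1 = CO2H to C15 = CHPh); (E)-cinnamyl bromide is taken as the commercial cinnamyl halide because ester enolates alkylate it more cleanly than the chloride.

**Route**

Step 1
Reactants: 1 tert-butyl acetate; 2 (E)-cinnamyl bromide
Product: 4 tert-butyl (4E)-5-phenylpent-4-enoate, via lithium enolate 3 (not isolated)
Conditions: LiN(iPr)2 (LDA), THF, −78 °C; then 2, −78 → 0 °C
Reagents that add atoms: none
Why: Ester enolate alkylation; the lithium enolate should attack the primary allylic bromide at its α-carbon (SN2) and leave the (E)-styryl geometry untouched.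

Step 2
Reactants: 4 tert-butyl (4E)-5-phenylpent-4-enoate
Product: 5 (4E)-5-phenylpent-4-en-1-ol
Conditions: LiAlH4, THF, 0 °C
Reagents that add atoms: none
Why: Hydride reduction of the ester to the primary alcohol; the isolated styrene is inert to LiAlH4.

Step 3
Reactants: 5 (4E)-5-phenylpent-4-en-1-ol
Product: 6 1-phenyl-5-{[(4E)-5-phenylpent-4-en-1-yl]sulfanyl}-1H-tetrazole
Conditions: 1-phenyl-1H-tetrazole-5-thiol, PPh3, DIAD, THF, 0 °C → rt
Reagents that add atoms: 1-phenyl-1H-tetrazole-5-thiol, Sc1nnnn1-c1ccccc1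
Why: Mitsunobu thioetherification of an unhindered primary alcohol with an acidic heteroaryl thiol.

Step 4
Reactants: 6 1-phenyl-5-{[(4E)-5-phenylpent-4-en-1-yl]sulfanyl}-1H-tetrazole
Product: 7 1-phenyl-5-{[(4E)-5-phenylpent-4-en-1-yl]sulfonyl}-1H-tetrazole
Conditions: H2O2 (30% aq), (NH4)6Mo7O24·4H2O (cat.), EtOH, 0 °C → rt
Reagents that add atoms: hydrogen peroxide, OO
Why: Molybdate-catalysed sulfide-to-sulfone oxidation, in which the peroxomolybdate should oxidise sulfur in preference to the styrenyl alkene.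

Step 5
Reactants: 8 (R)-citronellal
Product: 9 (4R)-4,8-dimethylnon-7-en-1-yne
Conditions: dimethyl (1-diazo-2-oxopropyl)phosphonate, K2CO3, MeOH, 0 °C → rt
Reagents that add atoms: dimethyl (1-diazo-2-oxopropyl)phosphonate, CC(=O)C(=[N+]=[N-])P(=O)(OC)OC
Why: Ohira–Bestmann (Seyferth–Gilbert) homologation of the aldehyde to the terminal alkyne; the methyl-bearing stereocentre is β to the carbonyl and cannot epimerise.

Step 6
Reactants: 9 (4R)-4,8-dimethylnon-7-en-1-yne; 10 formaldehyde (as paraformaldehyde)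
Product: 13 (2E,5R)-3,5,9-trimethyldeca-2,8-dien-1-ol, via alkenylalane 11 (not isolated), via lithium alkenylaluminate 12 (not isolated)
Conditions: AlMe3, Cp2ZrCl2 (cat.), CH2Cl2, 0 °C → rt; then n-BuLi, hexane/THF, −78 °C; then (CH2O)n, −78 °C → rt
Reagents that add atoms: trimethylaluminium, C[Al](C)C
Why: Negishi zirconium-catalysed methylalumination adds Me and Al syn with methyl on the internal carbon, and the derived aluminate is hydroxymethylated with retention to give the (E)-3-methylallylic alcohol, as in the geraniol synthesis from the analogous enyne.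

Step 7
Reactants: 13 (2E,5R)-3,5,9-trimethyldeca-2,8-dien-1-ol
Product: 14 [(2R,3R)-3-[(2R)-2,6-dimethylhept-5-en-1-yl]-3-methyloxiran-2-yl]methanol
Conditions: Ti(OiPr)4 (cat.), D-(−)-diethyl tartrate (cat.), t-BuOOH, 4 Å MS, CH2Cl2, −20 °C
Reagents that add atoms: tert-butyl hydroperoxide, CC(C)(C)OO
Why: Sharpless asymmetric epoxidation; D-(−)-tartrate gives the mirror-image outcome of the geraniol/L-(+)-tartrate case ((2S,3S)), so the (2R,3R)-epoxide forms and fixes the future C5 carbinol as (R) under reagent control, while the isolated trisubstituted alkene is not epoxidised.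

Step 8
Reactants: 14 [(2R,3R)-3-[(2R)-2,6-dimethylhept-5-en-1-yl]-3-methyloxiran-2-yl]methanol
Product: 15 (3R,5R)-3,5,9-trimethyldec-8-ene-1,3-diol
Conditions: NaAlH2(OCH2CH2OMe)2 (Red-Al), THF, 0 °C → rt
Reagents that add atoms: none
Why: Regioselective reductive opening of a 2,3-epoxy alcohol, with hydride delivered intramolecularly from the O1-bound aluminate to the less substituted C2, so the tertiary C–O bond is kept and its configuration retained.

Step 9
Reactants: 15 (3R,5R)-3,5,9-trimethyldec-8-ene-1,3-diol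
Product: 16 (3R,5R)-3,5,9-trimethyl-1,3-bis(triethylsilyloxy)dec-8-ene
Conditions: Et3SiOTf, 2,6-lutidine, CH2Cl2, −78 → 0 °C
Reagents that add atoms: triethylsilyl trifluoromethanesulfonate, CC[Si](CC)(CC)OS(=O)(=O)C(F)(F)F
Why: Silyl triflate silylation, reactive enough to cap the tertiary as well as the primary hydroxyl, so that the later aldehyde is not a free β-hydroxy aldehyde.

Step 10
Reactants: 16 (3R,5R)-3,5,9-trimethyl-1,3-bis(triethylsilyloxy)dec-8-ene
Product: 18 (3R,5R)-3,5,9-trimethyl-3-(triethylsilyloxy)dec-8-enal, via alkoxysulfonium chloride 17 (not isolated)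
Conditions: (COCl)2, DMSO, CH2Cl2, −78 → −30 °C; then Et3N, −78 °C → rt
Reagents that add atoms: none
Why: Swern oxidation applied directly to a primary triethylsilyl ether; chlorodimethylsulfonium chloride should cleave only the unhindered primary O–Si bond to the alkoxysulfonium salt, which Et3N collapses to the aldehyde while the tertiary silyl ether stays.

Step 11
Reactants: 18 (3R,5R)-3,5,9-trimethyl-3-(triethylsilyloxy)dec-8-enal
Product: 19 triethyl{[(4R,6R)-4,6,10-trimethylundec-9-en-1-yn-4-yl]oxy}silane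
Conditions: dimethyl (1-diazo-2-oxopropyl)phosphonate, K2CO3, MeOH, 0 °C → rt
Reagents that add atoms: dimethyl (1-diazo-2-oxopropyl)phosphonate, CC(=O)C(=[N+]=[N-])P(=O)(OC)OC
Why: Ohira–Bestmann homologation under mild carbonate conditions; the silyl cap on the β-oxygen blocks retro-aldol cleavage and the tertiary silyl ether is stable to K2CO3/MeOH.

Step 12
Reactants: 19 triethyl{[(4R,6R)-4,6,10-trimethylundec-9-en-1-yn-4-yl]oxy}silane; 10 formaldehyde (as paraformaldehyde)
Product: 22 (2E,5R,7R)-3,5,7,11-tetramethyl-5-(triethylsilyloxy)dodeca-2,10-dien-1-ol, via alkenylalane 20 (not isolated), via lithium alkenylaluminate 21 (not isolated)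
Conditions: AlMe3, Cp2ZrCl2 (cat.), CH2Cl2, 0 °C → rt; then n-BuLi, hexane/THF, −78 °C; then (CH2O)n, −78 °C → rt
Reagents that add atoms: trimethylaluminium, C[Al](C)C
Why: Second Negishi methylalumination/hydroxymethylation, syn and regioselective as in step 6; silyl ethers are tolerated by AlMe3/Cp2ZrCl2 at room temperature.

Step 13
Reactants: 22 (2E,5R,7R)-3,5,7,11-tetramethyl-5-(triethylsilyloxy)dodeca-2,10-dien-1-ol
Product: 23 [(2S,3S)-3-methyl-3-[(2R,4R)-2,4,8-trimethyl-2-(triethylsilyloxy)non-7-en-1-yl]oxiran-2-yl]methanol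
Conditions: Ti(OiPr)4 (cat.), L-(+)-diethyl tartrate (cat.), t-BuOOH, 4 Å MS, CH2Cl2, −20 °C
Reagents that add atoms: tert-butyl hydroperoxide, CC(C)(C)OO
Why: Sharpless asymmetric epoxidation with L-(+)-tartrate in the same sense as geraniol to (2S,3S)-epoxygeraniol, setting the future C3 carbinol under reagent control that should override the remote C5 and C7 centres.

Step 14
Reactants: 23 [(2S,3S)-3-methyl-3-[(2R,4R)-2,4,8-trimethyl-2-(triethylsilyloxy)non-7-en-1-yl]oxiran-2-yl]methanol
Product: 24 (3R,5R,7R)-3,5,7,11-tetramethyl-5-(triethylsilyloxy)dodec-10-ene-1,3-diol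
Conditions: NaAlH2(OCH2CH2OMe)2 (Red-Al), THF, 0 °C → rt
Reagents that add atoms: none
Why: Red-Al opening of the 2,3-epoxy alcohol at C2 by intramolecular hydride delivery, as in step 8, with the tertiary C–O bond and its configuration kept.

Step 15
Reactants: 24 (3R,5R,7R)-3,5,7,11-tetramethyl-5-(triethylsilyloxy)dodec-10-ene-1,3-diol
Product: 25 (3R,5R,7R)-3,5,7,11-tetramethyldodec-10-ene-1,3,5-triol
Conditions: Bu4NF, THF, rt → 40 °C
Reagents that add atoms: none
Why: Fluoride desilylation of the tertiary triethylsilyl ether, done before the two permanent silyl ethers are installed so that no selectivity between silyl groups is needed.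

Step 16
Reactants: 25 (3R,5R,7R)-3,5,7,11-tetramethyldodec-10-ene-1,3,5-triol
Product: 26 (3R,5R,7R)-1-[(tert-butyldiphenylsilyl)oxy]-3,5,7,11-tetramethyldodec-10-ene-3,5-diol
Conditions: t-BuPh2SiCl, imidazole, CH2Cl2, 0 °C → rt
Reagents that add atoms: tert-butyl(chloro)diphenylsilane, CC(C)(C)[Si](Cl)(c1ccccc1)c1ccccc1
Why: Selective silylation; the bulky chlorosilane reacts only with the primary hydroxyl and leaves both tertiary hydroxyls free.

Step 17
Reactants: 26 (3R,5R,7R)-1-[(tert-butyldiphenylsilyl)oxy]-3,5,7,11-tetramethyldodec-10-ene-3,5-diol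
Product: 28 (4R,6R,8R)-10-[(tert-butyldiphenylsilyl)oxy]-4,6,8-trimethyldecane-1,6,8-triol, via aldehyde 27 (not isolated)
Conditions: O3, CH2Cl2/MeOH, −78 °C; then NaBH4, −78 °C → rt
Reagents that add atoms: ozone, [O-][O+]=O
Why: Ozonolysis of the only alkene with reductive borohydride work-up, which removes the last C=C before the nitrogen chemistry and reveals C10 as a primary alcohol.

Step 18
Reactants: 28 (4R,6R,8R)-10-[(tert-butyldiphenylsilyl)oxy]-4,6,8-trimethyldecane-1,6,8-triol
Product: 29 (3R,5R,7R)-10-[(tert-butyldimethylsilyl)oxy]-1-[(tert-butyldiphenylsilyl)oxy]-3,5,7-trimethyldecane-3,5-diol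
Conditions: t-BuMe2SiCl, imidazole, CH2Cl2, 0 °C
Reagents that add atoms: tert-butyl(chloro)dimethylsilane, CC(C)(C)[Si](C)(C)Cl
Why: Selective silylation of the primary hydroxyl, giving C10 a silyl ether more acid-labile than the one at C1.

Step 19
Reactants: 29 (3R,5R,7R)-10-[(tert-butyldimethylsilyl)oxy]-1-[(tert-butyldiphenylsilyl)oxy]-3,5,7-trimethyldecane-3,5-diol
Product: 31 O,O′-[(3R,5R,7R)-10-[(tert-butyldimethylsilyl)oxy]-1-[(tert-butyldiphenylsilyl)oxy]-3,5,7-trimethyldecane-3,5-diyl]bis(hydroxylamine), via dipotassium dialkoxide 30 (not isolated)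
Conditions: KH, DMPU/THF, 0 °C; then 3,3-di-tert-butyloxaziridine, −40 °C → rt
Reagents that add atoms: 3,3-di-tert-butyloxaziridine, CC(C)(C)C1(NO1)C(C)(C)C
Why: Electrophilic O-amination of alkoxides with an N–H oxaziridine (alkoxide attacks nitrogen, di-tert-butyl ketone is released), a reaction type established for hindered potassium alkoxides; no C–O bond is broken, so both carbinol configurations are retained.

Step 20
Reactants: 31 O,O′-[(3R,5R,7R)-10-[(tert-butyldimethylsilyl)oxy]-1-[(tert-butyldiphenylsilyl)oxy]-3,5,7-trimethyldecane-3,5-diyl]bis(hydroxylamine)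
Product: 35 tert-butyl{2-[(3R,5R)-5-[(2R)-5-[(tert-butyldimethylsilyl)oxy]-2-methylpentyl]-3,5-dimethyl-1,2-dioxolan-3-yl]ethoxy}diphenylsilane, via cyclic dialkoxyhydrazine 32 (not isolated), via cyclic cis-hyponitrite 33 (not isolated), via 1,3-dioxyl diradical 34 (not isolated)
Conditions: PhI(OAc)2 (2.2 equiv), CH2Cl2 (high dilution), −40 → 20 °C, Ar, dark
Reagents that add atoms: none
Why: Proposed new method: PhI(OAc)2 should oxidise one aminooxy group of 31 to an electrophilic N-iodanyl/alkoxynitrene species that the neighbouring aminooxy nitrogen captures (seven-membered N–N ring closure to 32), and a second two-electron oxidation should give the ring-constrained cis-hyponitrite 33, which should lose N2 at or below room temperature to the singlet 1,3-dioxyl pair 34. The closest known chemistry is the oxidative coupling of O-alkylhydroxylamines to dialkyl hyponitrites, the cage recombination of tert-alkoxyl pairs from di-tert-alkyl hyponitrites to dialkyl peroxides, and the Pb(OAc)4 closure of ditertiary 1,3-bis(hydroperoxides) to tetraalkyl-1,2-dioxolanes with loss of O2, of which this is the nitrogen counterpart. The 1,2-dioxolane is closed by O–O radical–radical recombination of the tethered pair (five-membered closure by collapse of a 1,3-diradical, overall a ring contraction of the seven-membered dioxadiazepine by N2 extrusion). No stereocentre is created and no C–O bond is broken, so the C3 and C5 configurations set by the two epoxidations are carried through with retention. The step needs recombination to outrun β-scission to ketones, 1,5-hydrogen transfer, N2O loss to the oxetane and intermolecular N–N coupling; the three-atom tether holding a singlet pair, the fully substituted carbinol carbons, the absence of alkenes, low temperature and high dilution should secure it.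

Step 21
Reactants: 35 tert-butyl{2-[(3R,5R)-5-[(2R)-5-[(tert-butyldimethylsilyl)oxy]-2-methylpentyl]-3,5-dimethyl-1,2-dioxolan-3-yl]ethoxy}diphenylsilane
Product: 36 (4R)-5-[(3R,5R)-5-{2-[(tert-butyldiphenylsilyl)oxy]ethyl}-3,5-dimethyl-1,2-dioxolan-3-yl]-4-methylpentan-1-ol
Conditions: PPTS (cat.), MeOH, rt
Reagents that add atoms: none
Why: Acid-catalysed methanolysis of the primary tert-butyldimethylsilyl ether, which is far more acid-labile than the tert-butyldiphenylsilyl ether; the tetraalkyl peroxide is stable to mild acid.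

Step 22
Reactants: 36 (4R)-5-[(3R,5R)-5-{2-[(tert-butyldiphenylsilyl)oxy]ethyl}-3,5-dimethyl-1,2-dioxolan-3-yl]-4-methylpentan-1-ol
Product: 37 (4R)-5-[(3R,5R)-5-{2-[(tert-butyldiphenylsilyl)oxy]ethyl}-3,5-dimethyl-1,2-dioxolan-3-yl]-4-methylpentanal
Conditions: TEMPO (cat.), PhI(OAc)2, CH2Cl2, rt
Reagents that add atoms: none
Why: Oxoammonium (TEMPO/PhI(OAc)2) oxidation of a primary alcohol to the aldehyde under non-basic, non-reducing conditions that leave the O–O bond alone.

Step 23
Reactants: 37 (4R)-5-[(3R,5R)-5-{2-[(tert-butyldiphenylsilyl)oxy]ethyl}-3,5-dimethyl-1,2-dioxolan-3-yl]-4-methylpentanal; 7 1-phenyl-5-{[(4E)-5-phenylpent-4-en-1-yl]sulfonyl}-1H-tetrazole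
Product: 39 tert-butyl{2-[(3R,5R)-3,5-dimethyl-5-[(2R,5E,9E)-2-methyl-10-phenyldeca-5,9-dien-1-yl]-1,2-dioxolan-3-yl]ethoxy}diphenylsilane, via potassium sulfonyl carbanion 38 (not isolated)
Conditions: 7, KN(SiMe3)2 (KHMDS), DME, −60 °C; then 37, −60 °C → rt
Reagents that add atoms: none
Why: Julia–Kocienski olefination; the phenyltetrazolyl sulfone with a potassium base in DME should favour the (E)-alkene through the anti β-alkoxy sulfone and Smiles rearrangement, and the tetraalkyl dioxolane has no α-hydrogen for base-induced peroxide cleavage.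

Step 24
Reactants: 39 tert-butyl{2-[(3R,5R)-3,5-dimethyl-5-[(2R,5E,9E)-2-methyl-10-phenyldeca-5,9-dien-1-yl]-1,2-dioxolan-3-yl]ethoxy}diphenylsilane
Product: 40 2-[(3R,5R)-3,5-dimethyl-5-[(2R,5E,9E)-2-methyl-10-phenyldeca-5,9-dien-1-yl]-1,2-dioxolan-3-yl]ethan-1-ol
Conditions: Bu4NF, THF, 0 °C → rt
Reagents that add atoms: none
Why: Fluoride desilylation of the primary silyl ether; fluoride attacks only silicon and does not touch the peroxide or the diene.

Step 25
Reactants: 40 2-[(3R,5R)-3,5-dimethyl-5-[(2R,5E,9E)-2-methyl-10-phenyldeca-5,9-dien-1-yl]-1,2-dioxolan-3-yl]ethan-1-ol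
Product: 41 2-[(3S,5R)-3,5-dimethyl-5-[(2R,5E,9E)-2-methyl-10-phenyldeca-5,9-dien-1-yl]-1,2-dioxolan-3-yl]acetaldehyde
Conditions: TEMPO (cat.), PhI(OAc)2, CH2Cl2, 0 °C → rt
Reagents that add atoms: none
Why: Oxoammonium (TEMPO/PhI(OAc)2) oxidation to the aldehyde under non-basic conditions, which should avoid β-elimination of the peroxide oxygen; the disubstituted alkenes are tolerated (the descriptor at ring C3 changes to S by priority only).

Step 26
Reactants: 41 2-[(3S,5R)-3,5-dimethyl-5-[(2R,5E,9E)-2-methyl-10-phenyldeca-5,9-dien-1-yl]-1,2-dioxolan-3-yl]acetaldehyde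
Product: 42 2-[(3S,5R)-3,5-dimethyl-5-[(2R,5E,9E)-2-methyl-10-phenyldeca-5,9-dien-1-yl]-1,2-dioxolan-3-yl]acetic acid
Conditions: NaClO2, NaH2PO4, 2-methylbut-2-ene, t-BuOH/H2O, 0 °C → rt
Reagents that add atoms: sodium chlorite, [Na+].[O-]Cl=O
Why: Pinnick (Lindgren–Kraus) oxidation of the aldehyde to the acid in a mildly acidic buffer, with 2-methylbut-2-ene scavenging HOCl so that the two alkenes and the peroxide survive.

**Compound list**

1 | tert-butyl acetate | CC(=O)OC(C)(C)C | starting material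
2 | (E)-cinnamyl bromide | BrC/C=C/c1ccccc1 | starting material
3 | lithium enolate of tert-butyl acetate | C=C([O-])OC(C)(C)C.[Li+] | intermediate (not isolated)
4 | tert-butyl (4E)-5-phenylpent-4-enoate | CC(C)(C)OC(=O)CC/C=C/c1ccccc1 | intermediate
5 | (4E)-5-phenylpent-4-en-1-ol | OCCC/C=C/c1ccccc1 | intermediate
6 | 1-phenyl-5-{[(4E)-5-phenylpent-4-en-1-yl]sulfanyl}-1H-tetrazole | S(CCC/C=C/c1ccccc1)c1nnnn1-c1ccccc1 | intermediate
7 | 1-phenyl-5-{[(4E)-5-phenylpent-4-en-1-yl]sulfonyl}-1H-tetrazole | O=S(=O)(CCC/C=C/c1ccccc1)c1nnnn1-c1ccccc1 | intermediate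
8 | (R)-citronellal | C[C@H](CCC=C(C)C)CC=O | starting material
9 | (4R)-4,8-dimethylnon-7-en-1-yne | C[C@H](CCC=C(C)C)CC#C | intermediate
10 | formaldehyde (used as paraformaldehyde) | C=O | starting material
11 | dimethyl[(1E,4R)-2,4,8-trimethylnona-1,7-dien-1-yl]alane | C[C@H](CCC=C(C)C)C/C(C)=C/[Al](C)C | intermediate (not isolated)
12 | lithium butyl(dimethyl)[(1E,4R)-2,4,8-trimethylnona-1,7-dien-1-yl]aluminate | C[C@H](CCC=C(C)C)C/C(C)=C/[Al-](C)(C)CCCC.[Li+] | intermediate (not isolated)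
13 | (2E,5R)-3,5,9-trimethyldeca-2,8-dien-1-ol | C[C@H](CCC=C(C)C)C/C(C)=C/CO | intermediate
14 | [(2R,3R)-3-[(2R)-2,6-dimethylhept-5-en-1-yl]-3-methyloxiran-2-yl]methanol | C[C@H](CCC=C(C)C)C[C@@]1(C)O[C@@H]1CO | intermediate
15 | (3R,5R)-3,5,9-trimethyldec-8-ene-1,3-diol | C[C@H](CCC=C(C)C)C[C@@](C)(O)CCO | intermediate
16 | (3R,5R)-3,5,9-trimethyl-1,3-bis(triethylsilyloxy)dec-8-ene | C[C@H](CCC=C(C)C)C[C@@](C)(O[Si](CC)(CC)CC)CCO[Si](CC)(CC)CC | intermediate
17 | dimethyl{[(3R,5R)-3,5,9-trimethyl-3-(triethylsilyloxy)dec-8-en-1-yl]oxy}sulfonium chloride | C[C@H](CCC=C(C)C)C[C@@](C)(O[Si](CC)(CC)CC)CCO[S+](C)C.[Cl-] | intermediate (not isolated)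
18 | (3R,5R)-3,5,9-trimethyl-3-(triethylsilyloxy)dec-8-enal | C[C@H](CCC=C(C)C)C[C@@](C)(O[Si](CC)(CC)CC)CC=O | intermediate
19 | triethyl{[(4R,6R)-4,6,10-trimethylundec-9-en-1-yn-4-yl]oxy}silane | C[C@H](CCC=C(C)C)C[C@@](C)(O[Si](CC)(CC)CC)CC#C | intermediate
20 | (E)-alkenyl(dimethyl)alane from 19 | C[C@H](CCC=C(C)C)C[C@@](C)(O[Si](CC)(CC)CC)C/C(C)=C/[Al](C)C | intermediate (not isolated)
21 | lithium (E)-alkenyl(butyl)dimethylaluminate from 20 | C[C@H](CCC=C(C)C)C[C@@](C)(O[Si](CC)(CC)CC)C/C(C)=C/[Al-](C)(C)CCCC.[Li+] | intermediate (not isolated)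
22 | (2E,5R,7R)-3,5,7,11-tetramethyl-5-(triethylsilyloxy)dodeca-2,10-dien-1-ol | C[C@H](CCC=C(C)C)C[C@@](C)(O[Si](CC)(CC)CC)C/C(C)=C/CO | intermediate
23 | [(2S,3S)-3-methyl-3-[(2R,4R)-2,4,8-trimethyl-2-(triethylsilyloxy)non-7-en-1-yl]oxiran-2-yl]methanol | C[C@H](CCC=C(C)C)C[C@@](C)(O[Si](CC)(CC)CC)C[C@]1(C)O[C@H]1CO | intermediate
24 | (3R,5R,7R)-3,5,7,11-tetramethyl-5-(triethylsilyloxy)dodec-10-ene-1,3-diol | C[C@H](CCC=C(C)C)C[C@@](C)(O[Si](CC)(CC)CC)C[C@](C)(O)CCO | intermediate
25 | (3R,5R,7R)-3,5,7,11-tetramethyldodec-10-ene-1,3,5-triol | C[C@H](CCC=C(C)C)C[C@@](C)(O)C[C@](C)(O)CCO | intermediate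
26 | (3R,5R,7R)-1-[(tert-butyldiphenylsilyl)oxy]-3,5,7,11-tetramethyldodec-10-ene-3,5-diol | C[C@H](CCC=C(C)C)C[C@@](C)(O)C[C@](C)(O)CCO[Si](C(C)(C)C)(c1ccccc1)c1ccccc1 | intermediate
27 | (4R,6R,8R)-10-[(tert-butyldiphenylsilyl)oxy]-6,8-dihydroxy-4,6,8-trimethyldecanal | C[C@H](CCC=O)C[C@@](C)(O)C[C@](C)(O)CCO[Si](C(C)(C)C)(c1ccccc1)c1ccccc1 | intermediate (not isolated)
28 | (4R,6R,8R)-10-[(tert-butyldiphenylsilyl)oxy]-4,6,8-trimethyldecane-1,6,8-triol | C[C@H](CCCO)C[C@@](C)(O)C[C@](C)(O)CCO[Si](C(C)(C)C)(c1ccccc1)c1ccccc1 | intermediate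
29 | (3R,5R,7R)-10-[(tert-butyldimethylsilyl)oxy]-1-[(tert-butyldiphenylsilyl)oxy]-3,5,7-trimethyldecane-3,5-diol | C[C@H](CCCO[Si](C)(C)C(C)(C)C)C[C@@](C)(O)C[C@](C)(O)CCO[Si](C(C)(C)C)(c1ccccc1)c1ccccc1 | intermediate
30 | dipotassium 3,5-dialkoxide of 29 | C[C@H](CCCO[Si](C)(C)C(C)(C)C)C[C@@](C)([O-])C[C@](C)([O-])CCO[Si](C(C)(C)C)(c1ccccc1)c1ccccc1.[K+].[K+] | intermediate (not isolated)
31 | O,O′-[(3R,5R,7R)-10-[(tert-butyldimethylsilyl)oxy]-1-[(tert-butyldiphenylsilyl)oxy]-3,5,7-trimethyldecane-3,5-diyl]bis(hydroxylamine) | C[C@H](CCCO[Si](C)(C)C(C)(C)C)C[C@@](C)(ON)C[C@](C)(ON)CCO[Si](C(C)(C)C)(c1ccccc1)c1ccccc1 | intermediate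
32 | cyclic N,N′-dialkoxyhydrazine (5,7-dimethyl-1,4,2,3-dioxadiazepane carrying both side chains) | C[C@H](CCCO[Si](C)(C)C(C)(C)C)C[C@]1(C)C[C@@](C)(CCO[Si](C(C)(C)C)(c2ccccc2)c2ccccc2)ONNO1 | intermediate (not isolated)
33 | cyclic cis-hyponitrite (5,7-dimethyl-6,7-dihydro-5H-1,4,2,3-dioxadiazepine carrying both side chains) | C[C@H](CCCO[Si](C)(C)C(C)(C)C)C[C@]1(C)C[C@@](C)(CCO[Si](C(C)(C)C)(c2ccccc2)c2ccccc2)ON=NO1 | intermediate (not isolated)
34 | 1,3-dioxyl diradical (C3 and C5 alkoxyl radicals) | C[C@H](CCCO[Si](C)(C)C(C)(C)C)C[C@@](C)([O])C[C@](C)([O])CCO[Si](C(C)(C)C)(c1ccccc1)c1ccccc1 | intermediate (not isolated)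
35 | tert-butyl{2-[(3R,5R)-5-[(2R)-5-[(tert-butyldimethylsilyl)oxy]-2-methylpentyl]-3,5-dimethyl-1,2-dioxolan-3-yl]ethoxy}diphenylsilane | C[C@H](CCCO[Si](C)(C)C(C)(C)C)C[C@]1(C)C[C@@](C)(CCO[Si](C(C)(C)C)(c2ccccc2)c2ccccc2)OO1 | intermediate
36 | (4R)-5-[(3R,5R)-5-{2-[(tert-butyldiphenylsilyl)oxy]ethyl}-3,5-dimethyl-1,2-dioxolan-3-yl]-4-methylpentan-1-ol | C[C@H](CCCO)C[C@]1(C)C[C@@](C)(CCO[Si](C(C)(C)C)(c2ccccc2)c2ccccc2)OO1 | intermediate
37 | (4R)-5-[(3R,5R)-5-{2-[(tert-butyldiphenylsilyl)oxy]ethyl}-3,5-dimethyl-1,2-dioxolan-3-yl]-4-methylpentanal | C[C@H](CCC=O)C[C@]1(C)C[C@@](C)(CCO[Si](C(C)(C)C)(c2ccccc2)c2ccccc2)OO1 | intermediate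
38 | potassium α-sulfonyl carbanion of 7 | [K+].[CH-](CC/C=C/c1ccccc1)S(=O)(=O)c1nnnn1-c1ccccc1 | intermediate (not isolated)
39 | tert-butyl{2-[(3R,5R)-3,5-dimethyl-5-[(2R,5E,9E)-2-methyl-10-phenyldeca-5,9-dien-1-yl]-1,2-dioxolan-3-yl]ethoxy}diphenylsilane | C[C@H](CC/C=C/CC/C=C/c1ccccc1)C[C@]1(C)C[C@@](C)(CCO[Si](C(C)(C)C)(c2ccccc2)c2ccccc2)OO1 | intermediate
40 | 2-[(3R,5R)-3,5-dimethyl-5-[(2R,5E,9E)-2-methyl-10-phenyldeca-5,9-dien-1-yl]-1,2-dioxolan-3-yl]ethan-1-ol | C[C@H](CC/C=C/CC/C=C/c1ccccc1)C[C@]1(C)C[C@@](C)(CCO)OO1 | intermediate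
41 | 2-[(3S,5R)-3,5-dimethyl-5-[(2R,5E,9E)-2-methyl-10-phenyldeca-5,9-dien-1-yl]-1,2-dioxolan-3-yl]acetaldehyde | C[C@H](CC/C=C/CC/C=C/c1ccccc1)C[C@]1(C)C[C@@](C)(CC=O)OO1 | intermediate
42 | 2-[(3S,5R)-3,5-dimethyl-5-[(2R,5E,9E)-2-methyl-10-phenyldeca-5,9-dien-1-yl]-1,2-dioxolan-3-yl]acetic acid | C[C@H](CC/C=C/CC/C=C/c1ccccc1)C[C@]1(C)C[C@@](C)(CC(=O)O)OO1 | target

**Step count and risks**

Total step count: 26. Longest linear sequence: 22 steps (steps 5–26, from (R)-citronellal); the sulfone branch (steps 1–4) joins at step 23.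

Steps most likely to fail:

1. Step 20 (proposed new method). The cis-hyponitrite may extrude N2O and collapse to the oxetane instead of losing N2, the dioxyl pair may fragment by β-scission before it recombines, or the aminooxy groups may couple between molecules. Fallback with known chemistry, setting out from triol 28: acid-catalysed perhydrolysis of both tertiary hydroxyls (50% H2O2, catalytic H2SO4, Et2O, 0 °C) should give, through the tertiary cations, (4R)-10-[(tert-butyldiphenylsilyl)oxy]-6,8-dihydroperoxy-4,6,8-trimethyldecan-1-ol F1 as a mixture of diastereomers at the two peroxidised carbons. Pb(OAc)4 (CH2Cl2, −20 °C → rt) should then close the 1,2-dioxolane with loss of O2, as known for ditertiary 1,3-bis(hydroperoxides). This gives up stereocontrol at C3 and C5, so the (3R,5R) isomer would have to be separated from its three diastereomers by preparative HPLC; it is alcohol 36, where the route resumes.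

2. Step 19. The second amination of the hindered dialkoxide may stall, the first-formed aminooxy anion may be aminated on nitrogen, or the C1 silyl group may migrate to the C3 alkoxide under prolonged exposure to KH. Fallback, setting out from diol 29: a staged amination with the first nitrogen masked. One equivalent of KH and the oxaziridine should give the mono(aminooxy) alcohol F2 (the C3 regioisomer is given; the C5 regioisomer would be carried through alike and converges). Boc2O converts it to the N-Boc carbamate F3, whose nitrogen anion no longer competes for the oxaziridine. A second alkoxide amination (KH, 2 equiv) gives the carbamate-protected bis(aminooxy) compound F4, and Me3SiOTf/2,6-lutidine followed by MeOH removes the Boc group with both silyl ethers intact, returning bis(aminooxy) compound 31.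

3. Step 23. The sulfonyl carbanion or residual amide base may attack the O–O bond, or E selectivity at C10=C11 may erode. Fallback, setting out from alkene 26: the olefination is moved ahead of O–O bond formation. Ozonolysis of 26 with Me2S work-up gives aldehyde 27 as an isolated compound; Julia–Kocienski reaction with carbanion 38 on this peroxide-free aldehyde (the free tertiary hydroxyls are tolerated, since the sulfonyl carbanion is a weaker base than a tertiary alkoxide) gives the diene diol F5. Alkoxide amination as in step 19 gives the bis(aminooxy) diene F6, and oxidation under the conditions of step 20 would deliver diene dioxolane 39 directly. The price is that two alkenes are present during the nitrogen extrusion, so this is used only if the peroxide does not survive the olefination.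

**Further compounds**

F1 | step 20 | (4R)-10-[(tert-butyldiphenylsilyl)oxy]-6,8-dihydroperoxy-4,6,8-trimethyldecan-1-ol (mixture of C6/C8 diastereomers) | C[C@H](CCCO)CC(C)(OO)CC(C)(OO)CCO[Si](C(C)(C)C)(c1ccccc1)c1ccccc1
F2 | step 19 | (3R,5R,7R)-3-(aminooxy)-10-[(tert-butyldimethylsilyl)oxy]-1-[(tert-butyldiphenylsilyl)oxy]-3,5,7-trimethyldecan-5-ol | C[C@H](CCCO[Si](C)(C)C(C)(C)C)C[C@@](C)(O)C[C@](C)(ON)CCO[Si](C(C)(C)C)(c1ccccc1)c1ccccc1
F3 | step 19 | tert-butyl N-{[(3R,5R,7R)-10-[(tert-butyldimethylsilyl)oxy]-1-[(tert-butyldiphenylsilyl)oxy]-5-hydroxy-3,5,7-trimethyldecan-3-yl]oxy}carbamate | C[C@H](CCCO[Si](C)(C)C(C)(C)C)C[C@@](C)(O)C[C@](C)(ONC(=O)OC(C)(C)C)CCO[Si](C(C)(C)C)(c1ccccc1)c1ccccc1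
F4 | step 19 | tert-butyl N-{[(3R,5R,7R)-5-(aminooxy)-10-[(tert-butyldimethylsilyl)oxy]-1-[(tert-butyldiphenylsilyl)oxy]-3,5,7-trimethyldecan-3-yl]oxy}carbamate | C[C@H](CCCO[Si](C)(C)C(C)(C)C)C[C@@](C)(ON)C[C@](C)(ONC(=O)OC(C)(C)C)CCO[Si](C(C)(C)C)(c1ccccc1)c1ccccc1
F5 | step 23 | (3R,5R,7R,10E,14E)-1-[(tert-butyldiphenylsilyl)oxy]-3,5,7-trimethyl-15-phenylpentadeca-10,14-diene-3,5-diol | C[C@H](CC/C=C/CC/C=C/c1ccccc1)C[C@@](C)(O)C[C@](C)(O)CCO[Si](C(C)(C)C)(c1ccccc1)c1ccccc1
F6 | step 23 | O,O′-[(3R,5R,7R,10E,14E)-1-[(tert-butyldiphenylsilyl)oxy]-3,5,7-trimethyl-15-phenylpentadeca-10,14-diene-3,5-diyl]bis(hydroxylamine) | C[C@H](CC/C=C/CC/C=C/c1ccccc1)C[C@@](C)(ON)C[C@](C)(ON)CCO[Si](C(C)(C)C)(c1ccccc1)c1ccccc1
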